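**Plan**
Retrosynthesis: the C4 carbonyl is traced back to a silyl-protected carbinol; then O1–C8a (aryl ether), C3–C4 (aldol) and the B-ring C5'–C1'' bond to the hydrated geranyl chain are cut, in that order.
Enabling feature: O1 bridges A-ring carbon C8a and the benzylic stereocentre C2, and C8a is ortho to C4a, the carbon carrying C4. A C2 hydroxyl at the end of the C4–C3–C2 chain therefore reaches a sulfonate on C8a in a six-membered closure, and that sulfonate is made from one of the equivalent ortho phenols of phloroglucinaldehyde.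
Forward: the chain (geranyl acetate, hydrated at the distal alkene) is joined to the B ring (5-bromovanillin) by aryl–allyl coupling; the B-ring methyl ketone enolate adds to the A-ring triflate aldehyde; the pyran ring, the only ring made, closes by Pd-catalysed O1–C8a coupling; C4 oxidation and MOM removal finish.
Stereochemistry: C2 (S) comes from Noyori transfer hydrogenation of the aryl ketone with the (S,S)-TsDPEN–Ru catalyst and its C–O bond is never broken afterwards; the E-alkene is taken from geranyl acetate; the C4 epimers converge on oxidation.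

Key step: step 15

Remark: the carbinol carbon made in step 12 (later C4) is carried as an epimer mixture through 19–23 and is left undefined in their SMILES; the tertiary alcohol is masked as its triethylsilyl ether from step 2 to step 16.

Abbreviations used in the step lines: ArB = 3,4-bis(methoxymethoxy)-5-[(2E)-3,7-dimethyl-7-(triethylsilyloxy)oct-2-en-1-yl]phenyl; ArA = 2,4-bis(methoxymethoxy)-6-(trifluoromethanesulfonyloxy)phenyl.

**Route**

Step 1
Reactants: 1 geranyl acetate
Product: 3 (2E)-7-hydroxy-3,7-dimethyloct-2-en-1-yl acetate, via organomercurial acetate 2 (not isolated)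
Conditions: Hg(OAc)2, THF/H2O, rt; then aq. NaOH, NaBH4, 0 °C
Reagents that add atoms: water, O
Why: Oxymercuration–demercuration (Markovnikov hydration) should pick the electron-richer distal trisubstituted alkene, because the 2,3-alkene is deactivated by the allylic acetate, and the reductive demercuration leaves the E-alkene and the ester alone.

Step 2
Reactants: 3 (2E)-7-hydroxy-3,7-dimethyloct-2-en-1-yl acetate
Product: 4 (2E)-3,7-dimethyl-7-(triethylsilyloxy)oct-2-en-1-yl acetate
Conditions: TESOTf, 2,6-lutidine, CH2Cl2, −78 → 0 °C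
Reagents that add atoms: triethylsilyl trifluoromethanesulfonate, CC[Si](CC)(CC)OS(=O)(=O)C(F)(F)F
Why: Silyl triflate silylation is the standard way to cap a tertiary alcohol, and the TES ether keeps this hydroxyl from consuming organometallics and bases later and is removed by fluoride together with the C4 silyl ether.

Step 3
Reactants: 4 (2E)-3,7-dimethyl-7-(triethylsilyloxy)oct-2-en-1-yl acetate
Product: 5 (2E)-3,7-dimethyl-7-(triethylsilyloxy)oct-2-en-1-ol
Conditions: K2CO3 (cat.), MeOH, rt
Reagents that add atoms: none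
Why: Base-catalysed transesterification with methanol cleaves the primary acetate, while the hindered tertiary silyl ether should be stable to carbonate.

Step 4
Reactants: 5 (2E)-3,7-dimethyl-7-(triethylsilyloxy)oct-2-en-1-ol
Product: 6 (2E)-1-bromo-3,7-dimethyl-7-(triethylsilyloxy)oct-2-ene
Conditions: CBr4, PPh3, CH2Cl2, 0 °C
Reagents that add atoms: carbon tetrabromide, BrC(Br)(Br)Br
Why: The Appel reaction converts a primary allylic alcohol into the bromide under neutral conditions, so neither allylic transposition, E/Z scrambling nor silyl ether loss is expected.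

Step 5
Reactants: 7 5-bromovanillin
Product: 8 3-bromo-4,5-dihydroxybenzaldehyde
Conditions: AlCl3, pyridine, CH2Cl2, reflux; then aq. HCl
Reagents that add atoms: none
Why: Lewis acid-assisted O-demethylation, in which aluminium chelates the ortho hydroxy–methoxy pair and pyridine takes the methyl group, is the established route from 5-substituted vanillins to the catechols.

Step 6
Reactants: 8 3-bromo-4,5-dihydroxybenzaldehyde
Product: 9 3-bromo-4,5-bis(methoxymethoxy)benzaldehyde
Conditions: MOMCl, i-Pr2NEt, CH2Cl2, 0 °C → rt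
Reagents that add atoms: chloromethyl methyl ether, COCCl
Why: O-alkylation of both phenols with MOMCl and Hünig's base gives acetal ethers that tolerate organolithium, Grignard, enolate and palladium chemistry.

Step 7
Reactants: 9 3-bromo-4,5-bis(methoxymethoxy)benzaldehyde
Product: 10 rac-1-[3-bromo-4,5-bis(methoxymethoxy)phenyl]ethanol
Conditions: MeMgBr, THF, 0 °C; then H2O
Reagents that add atoms: methylmagnesium bromide, C[Mg]Br
Why: Grignard addition to the aldehyde installs the future acetyl carbon, and the aryl bromide does not exchange with MeMgBr at this temperature.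

Step 8
Reactants: 10 rac-1-[3-bromo-4,5-bis(methoxymethoxy)phenyl]ethanol; 6 (2E)-1-bromo-3,7-dimethyl-7-(triethylsilyloxy)oct-2-ene
Product: 13 rac-1-{3,4-bis(methoxymethoxy)-5-[(2E)-3,7-dimethyl-7-(triethylsilyloxy)oct-2-en-1-yl]phenyl}ethanol (ArB–CH(OH)CH3), via dilithio species 11 (not isolated), via arylcopper species 12 (not isolated)
Conditions: n-BuLi (2.1 equiv), THF, −78 °C; CuBr·SMe2 (1.0 equiv), −78 → −40 °C; then 6, −78 → 0 °C; H2O
Reagents that add atoms: none
Why: Deprotonation of the carbinol (in-situ protection as the alkoxide) and bromine–lithium exchange, transmetallation to copper and SN2 allylic alkylation should join the aryl carbon to the unhindered primary terminus of the allylic bromide, giving the linear E product.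

Step 9
Reactants: 13 ArB–CH(OH)CH3
Product: 14 1-{3,4-bis(methoxymethoxy)-5-[(2E)-3,7-dimethyl-7-(triethylsilyloxy)oct-2-en-1-yl]phenyl}ethanone (ArB–COCH3)
Conditions: Dess–Martin periodinane, pyridine, CH2Cl2, 0 °C → rt
Reagents that add atoms: none
Why: Dess–Martin oxidation of the secondary benzylic alcohol gives the aryl methyl ketone under buffered conditions that spare the acetal ethers, the silyl ether and the alkene.

Step 10
Reactants: 15 2,4,6-trihydroxybenzaldehyde
Product: 16 2-hydroxy-4,6-bis(methoxymethoxy)benzaldehyde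
Conditions: MOMCl (2.2 equiv), i-Pr2NEt, CH2Cl2, 0 °C
Reagents that add atoms: chloromethyl methyl ether, COCCl
Why: Selective O-alkylation is expected because, after the 4-OH and one ortho OH have reacted, the last ortho phenol is held in a hydrogen bond to the formyl group and is far less nucleophilic.

Step 11
Reactants: 16 2-hydroxy-4,6-bis(methoxymethoxy)benzaldehyde
Product: 17 2-formyl-3,5-bis(methoxymethoxy)phenyl trifluoromethanesulfonate
Conditions: Tf2O, pyridine, CH2Cl2, −20 → 0 °C
Reagents that add atoms: trifluoromethanesulfonic anhydride, O=S(=O)(OS(=O)(=O)C(F)(F)F)C(F)(F)F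
Why: O-sulfonylation of the remaining phenol with triflic anhydride turns the future C8a oxygen into the leaving group for the palladium step, as is routine for salicylaldehydes.

Step 12
Reactants: 14 ArB–COCH3; 17 2-formyl-3,5-bis(methoxymethoxy)phenyl trifluoromethanesulfonate
Product: 19 rac-1-ArB-3-hydroxy-3-ArA-propan-1-one, via lithium enolate 18 (not isolated)
Conditions: LDA, THF, −78 °C; then 17, −78 °C; AcOH quench at −78 °C
Reagents that add atoms: none
Why: Directed aldol addition of the kinetic lithium enolate to the non-enolisable aldehyde forms C3–C4 at low temperature, where the aryl triflate is inert, and the new carbinol centre may be racemic because it is later oxidised.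

Step 13
Reactants: 19 rac-1-ArB-3-hydroxy-3-ArA-propan-1-one
Product: 20 rac-1-ArB-3-(tert-butyldimethylsilyloxy)-3-ArA-propan-1-one
Conditions: TBSOTf, 2,6-lutidine, CH2Cl2, −78 °C
Reagents that add atoms: tert-butyldimethylsilyl trifluoromethanesulfonate, CC(C)(C)[Si](C)(C)OS(=O)(=O)C(F)(F)F
Why: Silyl triflate silylation of the hindered benzylic aldol hydroxyl blocks retro-aldol cleavage and dehydration to the chalcone and masks the C4 oxygen from palladium.

Step 14
Reactants: 20 rac-1-ArB-3-(tert-butyldimethylsilyloxy)-3-ArA-propan-1-one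
Product: 21 (1S)-1-ArB-3-(tert-butyldimethylsilyloxy)-3-ArA-propan-1-ol (C3 epimers)
Conditions: RuCl[(S,S)-TsDPEN](p-cymene) (5 mol %), HCO2H/Et3N (5:2), EtOAc, 30 °C
Reagents that add atoms: none
Why: Noyori asymmetric transfer hydrogenation with the (S,S) catalyst delivers hydride to aryl alkyl ketones to give the (S)-carbinol (aryl outranks CH2 as in 1-phenylethanol), and catalyst control should override the remote racemic silyloxy centre.

Step 15
Reactants: 21 (1S)-1-ArB-3-(tert-butyldimethylsilyloxy)-3-ArA-propan-1-ol (C3 epimers)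
Product: 22 (2S)-4-(tert-butyldimethylsilyloxy)-5,7-bis(methoxymethoxy)-2-ArB-chromane (C4 epimers)
Conditions: [Pd(allyl)Cl]2 (2.5 mol %), RockPhos (6 mol %), K3PO4 (2 equiv), toluene, 80 °C
Reagents that add atoms: none
Why: Pd(0) carrying the bulky di-tert-butyl biaryl phosphine adds oxidatively to the C8a–OTf bond, phosphate-assisted exchange places the C2 alkoxide on palladium, and C(sp2)–O reductive elimination releases the aryl ether (intramolecular Buchwald–Hartwig etherification). The closest known reaction type is the Pd-catalysed cyclisation of secondary alcohols onto ortho aryl halides or sulfonates to give 2-substituted chromans. The six-membered pyran ring closes in a 6-exo sense by forming O1–C8a through a seven-membered oxapalladacycle. No stereocentre is created: the carbinol C–O bond stays intact, so the S configuration from step 14 becomes C2 with retention, and C4 remains an epimer mixture. Reductive elimination must outrun β-hydride elimination of the benzylic palladium alkoxide, which the hindered electron-rich ligand enforces, and only one hydroxyl may engage, which the substrate secures because the C4 and tertiary oxygens are silylated and only the C2 oxygen can reach C8a. Holding C4 as a silyl ether and not as a ketone removes any retro-aldol or retro-oxa-Michael pathway under base, and the weak, insoluble K3PO4 limits S–O cleavage of the triflate.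

Step 16
Reactants: 22 (2S)-4-(tert-butyldimethylsilyloxy)-5,7-bis(methoxymethoxy)-2-ArB-chromane (C4 epimers)
Product: 23 (2S)-2-{3,4-bis(methoxymethoxy)-5-[(2E)-7-hydroxy-3,7-dimethyloct-2-en-1-yl]phenyl}-5,7-bis(methoxymethoxy)chroman-4-ol (C4 epimers)
Conditions: TBAF (excess), THF, rt → 40 °C
Reagents that add atoms: none
Why: Fluoride-mediated desilylation removes the secondary TBS and the tertiary TES ether together, and with no carbonyl yet in the ring the basic fluoride cannot open the pyran.

Step 17
Reactants: 23 the flavan-4-ol (C4 epimers)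
Product: 24 (2S)-2-{3,4-bis(methoxymethoxy)-5-[(2E)-7-hydroxy-3,7-dimethyloct-2-en-1-yl]phenyl}-5,7-bis(methoxymethoxy)chroman-4-one
Conditions: Dess–Martin periodinane, pyridine, CH2Cl2, 0 °C → rt
Reagents that add atoms: none
Why: Dess–Martin oxidation takes both benzylic C4 epimers to the single ketone without touching the tertiary alcohol, and the buffered neutral medium should not open the flavanone or epimerise C2.

Step 18
Reactants: 24 the tetra-MOM flavanone
Product: 25 propolin B, (2S)-2-{3,4-dihydroxy-5-[(2E)-7-hydroxy-3,7-dimethyloct-2-en-1-yl]phenyl}-5,7-dihydroxychroman-4-one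
Conditions: HCl (2 M, aq.)/MeOH 1:4, 40 °C, stopped at full conversion
Reagents that add atoms: none
Why: Acid-catalysed acetal methanolysis removes the four aryl MOM ethers, and dilute acid at moderate temperature is chosen to spare the tertiary alcohol, the trisubstituted alkene and the C2 configuration.

**Compound list**
1 | geranyl acetate, (2E)-3,7-dimethylocta-2,6-dien-1-yl acetate | CC(=O)OC/C=C(\C)CCC=C(C)C | starting material
2 | (2E)-6-(acetoxymercurio)-7-hydroxy-3,7-dimethyloct-2-en-1-yl acetate (racemic at C6) | CC(=O)OC/C=C(\C)CCC([Hg]OC(C)=O)C(C)(C)O | intermediate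
3 | (2E)-7-hydroxy-3,7-dimethyloct-2-en-1-yl acetate | CC(=O)OC/C=C(\C)CCCC(C)(C)O | intermediate
4 | (2E)-3,7-dimethyl-7-(triethylsilyloxy)oct-2-en-1-yl acetate | CC(=O)OC/C=C(\C)CCCC(C)(C)O[Si](CC)(CC)CC | intermediate
5 | (2E)-3,7-dimethyl-7-(triethylsilyloxy)oct-2-en-1-ol | OC/C=C(\C)CCCC(C)(C)O[Si](CC)(CC)CC | intermediate
6 | (2E)-1-bromo-3,7-dimethyl-7-(triethylsilyloxy)oct-2-ene | BrC/C=C(\C)CCCC(C)(C)O[Si](CC)(CC)CC | intermediate
7 | 5-bromovanillin, 3-bromo-4-hydroxy-5-methoxybenzaldehyde | COc1cc(C=O)cc(Br)c1O | starting material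
8 | 3-bromo-4,5-dihydroxybenzaldehyde | O=Cc1cc(O)c(O)c(Br)c1 | intermediate
9 | 3-bromo-4,5-bis(methoxymethoxy)benzaldehyde | COCOc1cc(C=O)cc(Br)c1OCOC | intermediate
10 | rac-1-[3-bromo-4,5-bis(methoxymethoxy)phenyl]ethanol | CC(O)c1cc(Br)c(OCOC)c(OCOC)c1 | intermediate
11 | lithium 1-[3-lithio-4,5-bis(methoxymethoxy)phenyl]ethoxide | [Li]OC(C)c1cc([Li])c(OCOC)c(OCOC)c1 | intermediate
12 | lithium 1-[3-cuprio-4,5-bis(methoxymethoxy)phenyl]ethoxide (arylcopper(I)) | [Li]OC(C)c1cc([Cu])c(OCOC)c(OCOC)c1 | intermediate
13 | rac-1-{3,4-bis(methoxymethoxy)-5-[(2E)-3,7-dimethyl-7-(triethylsilyloxy)oct-2-en-1-yl]phenyl}ethanol | C/C(=C\Cc1cc(C(C)O)cc(OCOC)c1OCOC)CCCC(C)(C)O[Si](CC)(CC)CC | intermediate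
14 | 1-{3,4-bis(methoxymethoxy)-5-[(2E)-3,7-dimethyl-7-(triethylsilyloxy)oct-2-en-1-yl]phenyl}ethanone | C/C(=C\Cc1cc(C(C)=O)cc(OCOC)c1OCOC)CCCC(C)(C)O[Si](CC)(CC)CC | intermediate
15 | 2,4,6-trihydroxybenzaldehyde | O=Cc1c(O)cc(O)cc1O | starting material
16 | 2-hydroxy-4,6-bis(methoxymethoxy)benzaldehyde | O=Cc1c(O)cc(OCOC)cc1OCOC | intermediate
17 | 2-formyl-3,5-bis(methoxymethoxy)phenyl trifluoromethanesulfonate | O=Cc1c(OS(=O)(=O)C(F)(F)F)cc(OCOC)cc1OCOC | intermediate
18 | lithium enolate of 14, lithium 1-{3,4-bis(methoxymethoxy)-5-[(2E)-3,7-dimethyl-7-(triethylsilyloxy)oct-2-en-1-yl]phenyl}ethenolate | C/C(=C\Cc1cc(C(=C)O[Li])cc(OCOC)c1OCOC)CCCC(C)(C)O[Si](CC)(CC)CC | intermediate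
19 | rac-1-{3,4-bis(methoxymethoxy)-5-[(2E)-3,7-dimethyl-7-(triethylsilyloxy)oct-2-en-1-yl]phenyl}-3-hydroxy-3-[2,4-bis(methoxymethoxy)-6-(trifluoromethanesulfonyloxy)phenyl]propan-1-one | C/C(=C\Cc1cc(C(=O)CC(O)c2c(OS(=O)(=O)C(F)(F)F)cc(OCOC)cc2OCOC)cc(OCOC)c1OCOC)CCCC(C)(C)O[Si](CC)(CC)CC | intermediate
20 | rac-1-{3,4-bis(methoxymethoxy)-5-[(2E)-3,7-dimethyl-7-(triethylsilyloxy)oct-2-en-1-yl]phenyl}-3-(tert-butyldimethylsilyloxy)-3-[2,4-bis(methoxymethoxy)-6-(trifluoromethanesulfonyloxy)phenyl]propan-1-one | C/C(=C\Cc1cc(C(=O)CC(O[Si](C)(C)C(C)(C)C)c2c(OS(=O)(=O)C(F)(F)F)cc(OCOC)cc2OCOC)cc(OCOC)c1OCOC)CCCC(C)(C)O[Si](CC)(CC)CC | intermediate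
21 | (1S)-1-{3,4-bis(methoxymethoxy)-5-[(2E)-3,7-dimethyl-7-(triethylsilyloxy)oct-2-en-1-yl]phenyl}-3-(tert-butyldimethylsilyloxy)-3-[2,4-bis(methoxymethoxy)-6-(trifluoromethanesulfonyloxy)phenyl]propan-1-ol, C3 epimer mixture | C/C(=C\Cc1cc([C@@H](O)CC(O[Si](C)(C)C(C)(C)C)c2c(OS(=O)(=O)C(F)(F)F)cc(OCOC)cc2OCOC)cc(OCOC)c1OCOC)CCCC(C)(C)O[Si](CC)(CC)CC | intermediate
22 | (2S)-2-{3,4-bis(methoxymethoxy)-5-[(2E)-3,7-dimethyl-7-(triethylsilyloxy)oct-2-en-1-yl]phenyl}-4-(tert-butyldimethylsilyloxy)-5,7-bis(methoxymethoxy)chromane, C4 epimer mixture | C/C(=C\Cc1cc([C@@H]2CC(O[Si](C)(C)C(C)(C)C)c3c(OCOC)cc(OCOC)cc3O2)cc(OCOC)c1OCOC)CCCC(C)(C)O[Si](CC)(CC)CC | intermediate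
23 | (2S)-2-{3,4-bis(methoxymethoxy)-5-[(2E)-7-hydroxy-3,7-dimethyloct-2-en-1-yl]phenyl}-5,7-bis(methoxymethoxy)chroman-4-ol, C4 epimer mixture | C/C(=C\Cc1cc([C@@H]2CC(O)c3c(OCOC)cc(OCOC)cc3O2)cc(OCOC)c1OCOC)CCCC(C)(C)O | intermediate
24 | (2S)-2-{3,4-bis(methoxymethoxy)-5-[(2E)-7-hydroxy-3,7-dimethyloct-2-en-1-yl]phenyl}-5,7-bis(methoxymethoxy)chroman-4-one | C/C(=C\Cc1cc([C@@H]2CC(=O)c3c(OCOC)cc(OCOC)cc3O2)cc(OCOC)c1OCOC)CCCC(C)(C)O | intermediate
25 | propolin B, (2S)-2-{3,4-dihydroxy-5-[(2E)-7-hydroxy-3,7-dimethyloct-2-en-1-yl]phenyl}-5,7-dihydroxychroman-4-one | C/C(=C\Cc1cc([C@@H]2CC(=O)c3c(O)cc(O)cc3O2)cc(O)c1O)CCCC(C)(C)O | target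

**Count and risks**
Total: 18 steps. Longest linear sequence: 13 steps from geranyl acetate (steps 1–4, 8, 9, 12–18).

Step 15 (aryl ether closure). What may go wrong: β-hydride elimination of the benzylic palladium alkoxide, which would return the ketone and reduce the triflate to the arene; S–O cleavage of the triflate by alkoxide or phosphate; or base-induced 1,5-migration of the silyl group from the C4 oxygen to the C2 oxygen. Fallback: the ring is closed from the other side, by forming O1–C2 with inversion. It sets out from 20, which is reduced with the enantiomeric RuCl[(R,R)-TsDPEN](p-cymene) catalyst under the step 14 conditions to the (1R)-carbinol triflate F1. The aryl triflate is then cleaved with aqueous Et4NOH in dioxane at rt to the (1R)-carbinol phenol F2. Mitsunobu cyclisation (PPh3, DIAD, THF, 0 °C) lets the phenol displace the activated benzylic oxygen with inversion and returns to the route at 22. Partial ionisation of the electron-rich benzylic centre would erode the configuration there, so this closure would be run cold and in a non-polar medium.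

Step 18 (global MOM removal). What may go wrong: acid-promoted attack of the freed 4'-phenol on the protonated side-chain alkene (chroman formation), solvolysis or dehydration of the tertiary alcohol, or acid-mediated ring opening with loss of configuration at C2. Fallback: a non-protic acetal exchange that sets out from 24. TMSOTf with 2,2'-bipyridyl in CH2Cl2 at 0 °C should convert the aryl MOM ethers (and the tertiary alcohol) into trimethylsilyl ethers, giving the pentakis(trimethylsilyl) ether F3. Stirring with water at rt hydrolyses the silyl ethers and returns to the route at 25.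

Step 14 (transfer hydrogenation). What may go wrong: poor facial selectivity for one of the two C3 epimers of the substrate, slow hydride transfer to the hindered electron-rich ketone, or β-elimination of the silyloxy group to the chalcone in the amine-containing medium. Fallback: the Ru-catalysed hydrogen transfer is replaced by an oxazaborolidine-directed borane reduction (Corey–Bakshi–Shibata). It sets out from 20, uses (R)-Me-CBS with catecholborane in toluene at −78 °C (a borane that should not hydroborate the trisubstituted alkene), and arrives directly at 21; no new compound is made (F0).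

**Further compounds**
F1 | step 15 | (1R)-1-{3,4-bis(methoxymethoxy)-5-[(2E)-3,7-dimethyl-7-(triethylsilyloxy)oct-2-en-1-yl]phenyl}-3-(tert-butyldimethylsilyloxy)-3-[2,4-bis(methoxymethoxy)-6-(trifluoromethanesulfonyloxy)phenyl]propan-1-ol, C3 epimer mixture | C/C(=C\Cc1cc([C@H](O)CC(O[Si](C)(C)C(C)(C)C)c2c(OS(=O)(=O)C(F)(F)F)cc(OCOC)cc2OCOC)cc(OCOC)c1OCOC)CCCC(C)(C)O[Si](CC)(CC)CC
F2 | step 15 | (1R)-1-{3,4-bis(methoxymethoxy)-5-[(2E)-3,7-dimethyl-7-(triethylsilyloxy)oct-2-en-1-yl]phenyl}-3-(tert-butyldimethylsilyloxy)-3-[2-hydroxy-4,6-bis(methoxymethoxy)phenyl]propan-1-ol, C3 epimer mixture | C/C(=C\Cc1cc([C@H](O)CC(O[Si](C)(C)C(C)(C)C)c2c(O)cc(OCOC)cc2OCOC)cc(OCOC)c1OCOC)CCCC(C)(C)O[Si](CC)(CC)CC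
F3 | step 18 | (2S)-5,7-bis(trimethylsilyloxy)-2-{3,4-bis(trimethylsilyloxy)-5-[(2E)-3,7-dimethyl-7-(trimethylsilyloxy)oct-2-en-1-yl]phenyl}chroman-4-one | C/C(=C\Cc1cc([C@@H]2CC(=O)c3c(O[Si](C)(C)C)cc(O[Si](C)(C)C)cc3O2)cc(O[Si](C)(C)C)c1O[Si](C)(C)C)CCCC(C)(C)O[Si](C)(C)C
F0 | step 14 | none | none
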